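**Remarks on the chemistry (assumptions)**
- Compound 1 (the 4‑O‑methyl ether of 2,4,6‑trihydroxyacetophenone) is taken as a commercial starting material.
- The diazo component is used as its benzyl ester, so that the carboxylic acid can later be freed by hydrogenolysis and not by base.
- Aryl glyoxal 5 is drawn as the free aldehyde, although it is expected to be handled as its hydrate.

## Analysis of the target

The target 20 is a 2‑aryl‑1‑benzofuran‑3‑carbaldehyde. Ring A (C3a, C4–C7, C7a) is pentasubstituted, with a hydroxyl at C4, a 3‑hydroxy‑3‑methylbutyl chain at C5, a methoxy group at C6 and only C7 unsubstituted. The furan ring (O1, C2, C3) carries the 2,4‑dihydroxyphenyl ring B at C2 and the formyl group at C3. There is no stereocentre, so every problem is one of regiochemistry and chemoselectivity. Three phenols and a tertiary alcohol must end up free while only the C6 oxygen is methylated, and the two oxygens ortho to C3a (O1 and the C4 hydroxyl) must be told apart although they stem from a symmetrical 1,3,5‑trioxygenated ring. The sensitive groups are the electron‑rich aldehyde (hydrogen‑bonded to the C4 hydroxyl and able to form a lactol with the 2′‑hydroxyl), the tertiary alcohol (which under strong acid dehydrates or is captured by the C4 hydroxyl as a chroman) and the oxidisable resorcinol ring B. The hard part is the fully substituted C2=C3 bond, wedged between ring B and the C4 oxygen, with the C3 carbon substituent at the aldehyde oxidation level. The strategy rests on C2: its bonds to O1, C3 and C1′ of ring B are the bonds that the carbene carbon of a ring B arylacetate makes when it is placed between the phenol oxygen and the ortho ketone carbon of a ring A acylphenol. The fourth substituent of that carbon, a carboxyl group, later leaves together with the C3 hydroxyl to aromatise the furan, and the formyl carbon enters as the acetal carbon of an aryl glyoxal, so C3 never needs a redox adjustment.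

## Retrosynthetic reasoning

**20 from 19.** The last operation only removes the two aryl silyl ethers of ring B. They are kept to the end because the free resorcinol is the most oxidisable part of the molecule, and because silyl ethers on ring B offer neither an O–H bond nor a C–H bond alpha to oxygen to the carbene used earlier.

**19 from 18.** The C2=C3 double bond is traced back to the β‑hydroxy acid 18: in the forward sense the C2–carboxyl bond and the C3–O bond are broken together. This is the right place because C3 is a tertiary benzylic carbon on a ring with three oxygen donors ortho and para to it, so it ionises under mild acid and the neighbouring carboxyl group leaves in a decarboxylative elimination. The same acid hydrolyses the dimethyl acetal to the formyl group and removes the triethylsilyl ether. The forward reaction must do this at room temperature so that the tertiary alcohol is neither dehydrated nor cyclised onto the C4 hydroxyl.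

**18 from 17.** Both benzyl groups of 17, the ester and the C4 ether, are cut in one hydrogenolysis. A benzyl ester is chosen because a base‑mediated ester hydrolysis of this hindered β‑hydroxy ester would risk retro‑aldol opening of the tertiary aldolate and loss of the aryl silyl ethers.

**17 from 11 and 15.** This is the central disconnection: O1–C2 and C2–C3 are cut, which takes out C2 as a carbene carbon and opens the furan ring. What is gained is a convergent union of a complete ring A piece (11) with a complete ring B piece (15), with the masked formyl group already on the carbon that becomes C3. The forward reaction has to let the rhodium carbene from 15 react with the single free phenol of 11 to give ylide 16, and then let 16 add to the ortho ketone faster than it transfers a proton. The two stereocentres formed are of no consequence.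

**15 from 14, 13 and 12.** The diazo group comes from diazo transfer to the benzylic methylene of 14. Compound 14 comes from 13 by silylation of both phenols, and 13 from the acid 12 by selective O‑alkylation of the carboxylate.

**11 from 7 and 10 (from 9 and 8).** The aryl–CH2 bond of the side chain is cut to the aryl iodide 7 and the B‑alkyl borane 10, which is made in the flask by hydroboration of 9, the silyl ether of 8. The cut is placed last in the ring A sequence because the tertiary triethylsilyl ether would not survive the oxidation and the acidic acetalisation that build the keto acetal. The coupling has to work on an iodide flanked by two alkoxy groups and in the presence of a free phenol, a ketone and an acetal.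

**7 from 6, 5 and 4.** The keto acetal is traced back through the aryl glyoxal 5 to the methyl ketone 4 (Riley oxidation, then aldehyde‑selective acetalisation). The phenol that will react in the key step stays silylated through these two steps, because a free hydroxyl ortho to the glyoxal would close onto the aldehyde carbon as a five‑membered cyclic acetal. It is freed (6 to 7) under buffered, non‑acidic conditions once the acetal is in place.

**4 from 3, 2 and 1.** The two ortho hydroxyls of the symmetrical ketone 1 are told apart in three moves. One is silylated (2), which breaks the symmetry without any question of regiochemistry. The remaining chelated hydroxyl directs iodination to its own ortho position (3). That hydroxyl is then benzylated (4). The benzyl ether thus ends up next to the iodine, on the oxygen that becomes the C4 hydroxyl, and the silyl ether sits on the oxygen that becomes O1.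

## Alternatives that were turned down

**Alternative 1: ring transposition of a 3‑aroylbenzofuran‑2‑one.** The disconnection is O1–C2, formed by attack of a ring A phenol on the ring B ketone. In the forward step the lactone A1 is opened by acid‑promoted methanolysis, a ring A hydroxyl condenses with the aroyl ketone with loss of water, and the former lactone carbonyl becomes the C3 ester of the benzofuran A2.
- For it: the core is reached in very few steps from simple pieces, no diazo compound is needed, and because ring A of A1 is symmetrical the reclosure has no regiochemical question.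
- Against it for this target: A2 has neither the C5 side chain nor the C6 methyl ether, and its C3 substituent is an ester that needs a reduction and a re‑oxidation (or a delicate partial reduction) on a polyphenol. Introducing the chain late would have to distinguish C5 from C7, both flanked by two oxygens. Introducing it before the transposition would make the two reclosing phenols non‑equivalent and give C5/C7 isomers.
- Comparison: on step economy to the bare ring system and on operational simplicity alternative 1 is stronger. The chosen strategy offers instead a ring closure in which the side chain and the aldehyde oxidation level are already present (11), and in which the regiochemistry is fixed by the one free hydroxyl.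

**Alternative 2: Danheiser benzannulation of ring A onto a furan.** The disconnection removes four bonds of ring A (C7–C7a, C4–C5, C6–C7, C3a–C4). In the forward step the furyl diazo ketone A3 is irradiated; Wolff rearrangement gives a furyl ketene, which adds to the methoxyalkyne A4, and ring opening and 6π closure of the resulting cyclobutenone on heating give the benzofuran ester A5.
- For it: the polarisation of A4 places hydroxyl, chain and methoxy group at C4, C5 and C6 without any differentiation of phenols, and the C4 hydroxyl emerges free.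
- Against it: A3 is a tetrasubstituted furan that needs its own multistep synthesis, A4 is a sensitive alkoxyalkyne, the step is photochemical, and the C3 ester of A5 again needs redox adjustment to the aldehyde next to a free phenol.
- Comparison: on regiocontrol of ring A alternative 2 is stronger than the sequence 1 to 4, which relies on directing effects. The chosen strategy offers commercial aromatic starting materials, no photochemistry and the formyl carbon at the right oxidation level from the start.

**Alternative 3: coumestan by oxidative C–H closure of O1–C7a.** The disconnection is O1–C7a. In the forward step the enolic hydroxyl of the 3‑aryl‑4‑hydroxycoumarin A6 is joined to the only free ortho C–H of its ring A aryl group by a divalent palladium catalyst and an oxidant, giving the coumestan A7, the lactone form of the target skeleton.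
- For it: the C–H site is unambiguous, no congested aldol is involved, and the lactone of A7 ties the C3 carbon to the 2′‑oxygen as a built‑in protecting group. One partial reduction of the lactone would give the lactol tautomer of the hydroxy aldehyde.
- Against it: A6 needs a ring A arylacetic acid building block with four contiguous substituents, which is as laborious as 11. The free tertiary alcohol and the electron‑rich arenes must survive oxidative palladium chemistry. The partial reduction can overshoot to the diol. The acetal protecting groups must be removed with acid while the C4 hydroxyl and the tertiary alcohol are both free, which invites chroman formation.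
- Comparison: on the security of the furan closure alternative 3 is as strong or stronger. The chosen strategy offers greater convergence (two fragments of similar size joined in the ring‑forming step), an endgame without hydride reagents, and benzyl and silyl groups that leave under neutral or buffered conditions.

Key step: step 12

## Route

**Step 1**
Reactants: 1 2′,6′‑dihydroxy‑4′‑methoxyacetophenone
Product: 2 1‑[2‑hydroxy‑4‑methoxy‑6‑(triisopropylsilyloxy)phenyl]ethan‑1‑one
Conditions: TIPSCl (1.05 equiv), imidazole, DMF, 0 °C to rt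
Reagents that add atoms: triisopropylsilyl chloride, CC(C)[Si](Cl)(C(C)C)C(C)C
Why: Silylation of a phenol; the two hydroxyls of 1 are equivalent, and once one is silylated the other is locked in a hydrogen bond to the now more hindered ketone, so the reaction should stop at the mono ether.

**Step 2**
Reactants: 2 1‑[2‑hydroxy‑4‑methoxy‑6‑(triisopropylsilyloxy)phenyl]ethan‑1‑one
Product: 3 1‑[2‑hydroxy‑3‑iodo‑4‑methoxy‑6‑(triisopropylsilyloxy)phenyl]ethan‑1‑one
Conditions: NIS (1.0 equiv), MeCN, 0 °C to rt
Reagents that add atoms: N‑iodosuccinimide, O=C1CCC(=O)N1I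
Why: Electrophilic aromatic iodination directed by the free chelated hydroxyl to its ortho position C3; the other open position C5 lies between the methoxy group and the bulky silyloxy group and should be shielded, which also limits double iodination.

**Step 3**
Reactants: 3 1‑[2‑hydroxy‑3‑iodo‑4‑methoxy‑6‑(triisopropylsilyloxy)phenyl]ethan‑1‑one
Product: 4 1‑[2‑(benzyloxy)‑3‑iodo‑4‑methoxy‑6‑(triisopropylsilyloxy)phenyl]ethan‑1‑one
Conditions: BnBr, K2CO3, DMF, rt
Reagents that add atoms: benzyl bromide, BrCc1ccccc1
Why: Williamson ether synthesis; the phenol flanked by iodine and the acyl group is acidic and its phenoxide is benzylated, which puts the benzyl group on the oxygen next to the future side chain, while anhydrous carbonate does not attack the hindered aryl silyl ether.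

**Step 4**
Reactants: 4 1‑[2‑(benzyloxy)‑3‑iodo‑4‑methoxy‑6‑(triisopropylsilyloxy)phenyl]ethan‑1‑one
Product: 5 2‑[2‑(benzyloxy)‑3‑iodo‑4‑methoxy‑6‑(triisopropylsilyloxy)phenyl]‑2‑oxoacetaldehyde
Conditions: SeO2, 1,4‑dioxane/H2O, 90 °C
Reagents that add atoms: selenium dioxide, O=[Se]=O
Why: Riley oxidation of an aryl methyl ketone to the aryl glyoxal; it runs through the enol, so the twist of the di‑ortho‑substituted ketone does not block it (as with mesityl methyl ketone), and aryl iodide, benzyl ether and aryl silyl ether are inert to SeO2.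

**Step 5**
Reactants: 5 2‑[2‑(benzyloxy)‑3‑iodo‑4‑methoxy‑6‑(triisopropylsilyloxy)phenyl]‑2‑oxoacetaldehyde
Product: 6 1‑[2‑(benzyloxy)‑3‑iodo‑4‑methoxy‑6‑(triisopropylsilyloxy)phenyl]‑2,2‑dimethoxyethan‑1‑one
Conditions: HC(OMe)3, MeOH, TsOH·H2O (cat.), rt
Reagents that add atoms: trimethyl orthoformate, COC(OC)OC; methanol, CO
Why: Acid‑catalysed acetalisation, selective for the aldehyde because the ketone is buried between the di‑ortho‑substituted ring and the acetal carbon; the phenol is kept silylated here since a free ortho hydroxyl would add to the aldehyde carbon and give a cyclic mixed acetal, and the aryl triisopropylsilyl ether tolerates the mild acid.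

**Step 6**
Reactants: 6 1‑[2‑(benzyloxy)‑3‑iodo‑4‑methoxy‑6‑(triisopropylsilyloxy)phenyl]‑2,2‑dimethoxyethan‑1‑one
Product: 7 1‑[2‑(benzyloxy)‑6‑hydroxy‑3‑iodo‑4‑methoxyphenyl]‑2,2‑dimethoxyethan‑1‑one
Conditions: TBAF, AcOH, THF, 0 °C
Reagents that add atoms: none
Why: Fluoride‑induced cleavage of an aryl silyl ether, fast because the ortho‑acyl phenoxide is a good leaving group; the buffered non‑acidic medium leaves the dimethyl acetal, benzyl ether and aryl iodide untouched.

**Step 7**
Reactants: 8 2‑methylbut‑3‑en‑2‑ol
Product: 9 triethyl[(2‑methylbut‑3‑en‑2‑yl)oxy]silane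
Conditions: TESOTf, 2,6‑lutidine, CH2Cl2, −78 to 0 °C
Reagents that add atoms: triethylsilyl trifluoromethanesulfonate, CC[Si](CC)(CC)OS(=O)(=O)C(F)(F)F
Why: Silylation of a tertiary alcohol with a silyl triflate and a hindered base, the standard way to silylate hindered hydroxyls; the ether removes the only aliphatic O–H bond that could compete in the carbene step.

**Step 8**
Reactants: 9 triethyl[(2‑methylbut‑3‑en‑2‑yl)oxy]silane; 7 1‑[2‑(benzyloxy)‑6‑hydroxy‑3‑iodo‑4‑methoxyphenyl]‑2,2‑dimethoxyethan‑1‑one
Product: 11 1‑[2‑(benzyloxy)‑6‑hydroxy‑4‑methoxy‑3‑(3‑methyl‑3‑triethylsilyloxybutyl)phenyl]‑2,2‑dimethoxyethan‑1‑one, via B‑alkyl‑9‑BBN adduct 10 (not isolated)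
Conditions: 9‑BBN‑H (slightly less than 1 equiv relative to 9), THF, 0 °C to rt; then 7, Pd(OAc)2, SPhos, K3PO4 (3 M aq), THF, 60 °C
Reagents that add atoms: 9‑borabicyclo[3.3.1]nonane (9‑BBN‑H), B1C2CCCC1CCC2 (its boron and carbons are found in intermediate 10; in 11 only one of its hydrogens remains)
Why: Anti‑Markovnikov hydroboration of the terminal alkene followed by B‑alkyl Suzuki–Miyaura coupling; zerovalent palladium formed in situ with the bulky electron‑rich biaryl phosphine should insert into the C–I bond despite the two flanking alkoxy groups, and the aqueous phosphate tolerates ketone, acetal, benzyl ether and tertiary silyl ether while the free phenol only consumes base. Keeping the borane free of residual B–H avoids reduction of the ketone.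

**Step 9**
Reactants: 12 2,4‑dihydroxyphenylacetic acid
Product: 13 benzyl (2,4‑dihydroxyphenyl)acetate
Conditions: BnBr, KHCO3, DMF, rt
Reagents that add atoms: benzyl bromide, BrCc1ccccc1
Why: O‑Alkylation of a carboxylate; hydrogen carbonate deprotonates only the carboxylic acid, so the two phenols stay free and the ester forms selectively.

**Step 10**
Reactants: 13 benzyl (2,4‑dihydroxyphenyl)acetate
Product: 14 benzyl [2,4‑bis(triisopropylsilyloxy)phenyl]acetate
Conditions: TIPSCl (2.4 equiv), imidazole, DMF, rt to 40 °C
Reagents that add atoms: triisopropylsilyl chloride, CC(C)[Si](Cl)(C(C)C)C(C)C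
Why: Silylation of both phenols; it also removes the risk of lactonisation of the ortho hydroxyl onto the ester and gives ring B oxygen substituents without C–H bonds alpha to oxygen.

**Step 11**
Reactants: 14 benzyl [2,4‑bis(triisopropylsilyloxy)phenyl]acetate
Product: 15 benzyl 2‑diazo‑2‑[2,4‑bis(triisopropylsilyloxy)phenyl]acetate
Conditions: p‑ABSA, DBU, MeCN, 0 °C to rt
Reagents that add atoms: 4‑acetamidobenzenesulfonyl azide, CC(=O)Nc1ccc(cc1)S(=O)(=O)N=[N+]=[N-]
Why: Regitz diazo transfer to the enolate of an arylacetate, the standard entry to aryldiazoacetates; DBU is not nucleophilic and should leave the aryl silyl ethers alone.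

**Step 12**
Reactants: 11 1‑[2‑(benzyloxy)‑6‑hydroxy‑4‑methoxy‑3‑(3‑methyl‑3‑triethylsilyloxybutyl)phenyl]‑2,2‑dimethoxyethan‑1‑one; 15 benzyl 2‑diazo‑2‑[2,4‑bis(triisopropylsilyloxy)phenyl]acetate
Product: 17 benzyl 4‑(benzyloxy)‑2‑[2,4‑bis(triisopropylsilyloxy)phenyl]‑3‑(dimethoxymethyl)‑3‑hydroxy‑6‑methoxy‑5‑(3‑methyl‑3‑triethylsilyloxybutyl)‑2,3‑dihydro‑1‑benzofuran‑2‑carboxylate (racemic, relative configuration at C2/C3 left open), via oxonium ylide 16 (not isolated)
Conditions: Rh2(OAc)4 (2 mol %), 4 Å MS, CH2Cl2, 40 °C, 15 (1.5 equiv) added slowly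
Reagents that add atoms: none
Why: Rh2(OAc)4, a dimer of divalent rhodium, extrudes dinitrogen from 15 to give an electrophilic donor/acceptor rhodium carbene, which is attacked by the only free O–H group, the phenol of 11, to give the oxonium ylide 16 (free or as its rhodium‑bound enol). Before the usual 1,2‑proton shift can complete a plain O–H insertion, the enol carbon of 16 adds to the neighbouring ketone, which is held close by the hydrogen bond and made electrophilic by the inductive pull of the acetal, while the oxonium proton passes to the carbonyl oxygen; O1–C2 and C2–C3 are thus formed in one operation. The closest known reaction type is the Rh2(OAc)4‑catalysed O–H insertion of aryldiazoacetates into 2‑hydroxyaryl ketones with intramolecular aldol‑type trapping, which gives 3‑hydroxy‑2,3‑dihydrobenzofuran‑2‑carboxylates. The dihydrofuran ring closes in a 5‑(enolexo)‑exo‑trig aldol mode. The stereocentres C2 and C3 arise together in the C–C bond formation; their relative configuration is decided by the compact hydrogen‑bonded transition state (expected to place the C3 hydroxyl cis to the ester), the achiral catalyst gives a racemate, and neither matters because both centres are erased in step 14. The step needs O–H insertion to beat carbene dimerisation and C–H insertion, and aldol closure to beat proton transfer: slow addition keeps the diazo concentration low, the ring B oxygens and the tertiary alcohol carry silyl groups that offer no O–H bond and no C–H bond alpha to oxygen within reach of the carbene, and the activated ketone sits ortho to the reacting oxygen.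

**Step 13**
Reactants: 17 benzyl 4‑(benzyloxy)‑2‑[2,4‑bis(triisopropylsilyloxy)phenyl]‑3‑(dimethoxymethyl)‑3‑hydroxy‑6‑methoxy‑5‑(3‑methyl‑3‑triethylsilyloxybutyl)‑2,3‑dihydro‑1‑benzofuran‑2‑carboxylate
Product: 18 2‑[2,4‑bis(triisopropylsilyloxy)phenyl]‑3‑(dimethoxymethyl)‑3,4‑dihydroxy‑6‑methoxy‑5‑(3‑methyl‑3‑triethylsilyloxybutyl)‑2,3‑dihydro‑1‑benzofuran‑2‑carboxylic acid (racemic, relative configuration left open)
Conditions: H2 (1 atm), Pd/C, EtOAc, rt
Reagents that add atoms: none
Why: Hydrogenolysis of a benzyl ester and an aryl benzyl ether on palladium, neutral conditions that avoid the retro‑aldol risk of a basic ester hydrolysis; silyl ethers and the acetal are stable in ethyl acetate, and the benzylic C–O bonds at the fully substituted C2 and C3 are too hindered to adsorb and should react far more slowly than the two primary benzyl groups.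

**Step 14**
Reactants: 18 2‑[2,4‑bis(triisopropylsilyloxy)phenyl]‑3‑(dimethoxymethyl)‑3,4‑dihydroxy‑6‑methoxy‑5‑(3‑methyl‑3‑triethylsilyloxybutyl)‑2,3‑dihydro‑1‑benzofuran‑2‑carboxylic acid
Product: 19 2‑[2,4‑bis(triisopropylsilyloxy)phenyl]‑4‑hydroxy‑5‑(3‑hydroxy‑3‑methylbutyl)‑6‑methoxy‑1‑benzofuran‑3‑carbaldehyde
Conditions: HCl (1 M aq), THF, rt
Reagents that add atoms: water, O
Why: Acid‑promoted decarboxylative dehydration of a β‑hydroxy acid (E1‑type decarboxylative elimination): the C3 hydroxyl ionises to a cation stabilised by the three oxygen donors of ring A, the neighbouring carboxyl group leaves as carbon dioxide and the furan becomes aromatic whatever the relative configuration of 18. The acetal, now vinylogous to the furan oxygen, then hydrolyses readily to the aldehyde, and the triethylsilyl ether is cleaved by the same dilute acid, which at room temperature should not ionise the tertiary alcohol or cleave the aryl triisopropylsilyl ethers.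

**Step 15**
Reactants: 19 2‑[2,4‑bis(triisopropylsilyloxy)phenyl]‑4‑hydroxy‑5‑(3‑hydroxy‑3‑methylbutyl)‑6‑methoxy‑1‑benzofuran‑3‑carbaldehyde
Product: 20 2‑(2,4‑dihydroxyphenyl)‑4‑hydroxy‑5‑(3‑hydroxy‑3‑methylbutyl)‑6‑methoxy‑1‑benzofuran‑3‑carbaldehyde
Conditions: TBAF (2.2 equiv), AcOH, THF, 0 °C
Reagents that add atoms: none
Why: Fluoride‑induced cleavage of the two aryl silyl ethers; buffering with acetic acid keeps the medium from becoming basic enough to harm the phenolic aldehyde, and nothing else in the molecule reacts with fluoride.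

## Compound list

1 | 2′,6′‑dihydroxy‑4′‑methoxyacetophenone | CC(=O)c1c(O)cc(OC)cc1O | starting material
2 | 1‑[2‑hydroxy‑4‑methoxy‑6‑(triisopropylsilyloxy)phenyl]ethan‑1‑one | CC(=O)c1c(O)cc(OC)cc1O[Si](C(C)C)(C(C)C)C(C)C | intermediate
3 | 1‑[2‑hydroxy‑3‑iodo‑4‑methoxy‑6‑(triisopropylsilyloxy)phenyl]ethan‑1‑one | CC(=O)c1c(O)c(I)c(OC)cc1O[Si](C(C)C)(C(C)C)C(C)C | intermediate
4 | 1‑[2‑(benzyloxy)‑3‑iodo‑4‑methoxy‑6‑(triisopropylsilyloxy)phenyl]ethan‑1‑one | CC(=O)c1c(OCc2ccccc2)c(I)c(OC)cc1O[Si](C(C)C)(C(C)C)C(C)C | intermediate
5 | 2‑[2‑(benzyloxy)‑3‑iodo‑4‑methoxy‑6‑(triisopropylsilyloxy)phenyl]‑2‑oxoacetaldehyde | O=CC(=O)c1c(OCc2ccccc2)c(I)c(OC)cc1O[Si](C(C)C)(C(C)C)C(C)C | intermediate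
6 | 1‑[2‑(benzyloxy)‑3‑iodo‑4‑methoxy‑6‑(triisopropylsilyloxy)phenyl]‑2,2‑dimethoxyethan‑1‑one | COC(OC)C(=O)c1c(OCc2ccccc2)c(I)c(OC)cc1O[Si](C(C)C)(C(C)C)C(C)C | intermediate
7 | 1‑[2‑(benzyloxy)‑6‑hydroxy‑3‑iodo‑4‑methoxyphenyl]‑2,2‑dimethoxyethan‑1‑one | COC(OC)C(=O)c1c(OCc2ccccc2)c(I)c(OC)cc1O | intermediate
8 | 2‑methylbut‑3‑en‑2‑ol | C=CC(C)(C)O | starting material
9 | triethyl[(2‑methylbut‑3‑en‑2‑yl)oxy]silane | C=CC(C)(C)O[Si](CC)(CC)CC | intermediate
10 | 9‑[3‑methyl‑3‑(triethylsilyloxy)butyl]‑9‑borabicyclo[3.3.1]nonane (formed in the flask, not isolated) | CC[Si](CC)(CC)OC(C)(C)CCB1C2CCCC1CCC2 | intermediate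
11 | 1‑[2‑(benzyloxy)‑6‑hydroxy‑4‑methoxy‑3‑(3‑methyl‑3‑triethylsilyloxybutyl)phenyl]‑2,2‑dimethoxyethan‑1‑one | COC(OC)C(=O)c1c(O)cc(OC)c(CCC(C)(C)O[Si](CC)(CC)CC)c1OCc1ccccc1 | intermediate
12 | 2,4‑dihydroxyphenylacetic acid | O=C(O)Cc1ccc(O)cc1O | starting material
13 | benzyl (2,4‑dihydroxyphenyl)acetate | O=C(Cc1ccc(O)cc1O)OCc1ccccc1 | intermediate
14 | benzyl [2,4‑bis(triisopropylsilyloxy)phenyl]acetate | O=C(Cc1ccc(O[Si](C(C)C)(C(C)C)C(C)C)cc1O[Si](C(C)C)(C(C)C)C(C)C)OCc1ccccc1 | intermediate
15 | benzyl 2‑diazo‑2‑[2,4‑bis(triisopropylsilyloxy)phenyl]acetate | O=C(OCc1ccccc1)C(=[N+]=[N-])c1ccc(O[Si](C(C)C)(C(C)C)C(C)C)cc1O[Si](C(C)C)(C(C)C)C(C)C | intermediate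
16 | oxonium ylide from the phenol oxygen of 11 and the carbene carbon of 15 (formed in the flask, not isolated) | COC(OC)C(=O)c1c([OH+][C-](C(=O)OCc2ccccc2)c2ccc(O[Si](C(C)C)(C(C)C)C(C)C)cc2O[Si](C(C)C)(C(C)C)C(C)C)cc(OC)c(CCC(C)(C)O[Si](CC)(CC)CC)c1OCc1ccccc1 | intermediate
17 | benzyl 4‑(benzyloxy)‑2‑[2,4‑bis(triisopropylsilyloxy)phenyl]‑3‑(dimethoxymethyl)‑3‑hydroxy‑6‑methoxy‑5‑(3‑methyl‑3‑triethylsilyloxybutyl)‑2,3‑dihydro‑1‑benzofuran‑2‑carboxylate (racemic; relative configuration at C2/C3 not controlled and not needed) | O=C(OCc1ccccc1)C1(c2ccc(O[Si](C(C)C)(C(C)C)C(C)C)cc2O[Si](C(C)C)(C(C)C)C(C)C)Oc2cc(OC)c(CCC(C)(C)O[Si](CC)(CC)CC)c(OCc3ccccc3)c2C1(O)C(OC)OC | intermediate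
18 | 2‑[2,4‑bis(triisopropylsilyloxy)phenyl]‑3‑(dimethoxymethyl)‑3,4‑dihydroxy‑6‑methoxy‑5‑(3‑methyl‑3‑triethylsilyloxybutyl)‑2,3‑dihydro‑1‑benzofuran‑2‑carboxylic acid (racemic; relative configuration not controlled and not needed) | O=C(O)C1(c2ccc(O[Si](C(C)C)(C(C)C)C(C)C)cc2O[Si](C(C)C)(C(C)C)C(C)C)Oc2cc(OC)c(CCC(C)(C)O[Si](CC)(CC)CC)c(O)c2C1(O)C(OC)OC | intermediate
19 | 2‑[2,4‑bis(triisopropylsilyloxy)phenyl]‑4‑hydroxy‑5‑(3‑hydroxy‑3‑methylbutyl)‑6‑methoxy‑1‑benzofuran‑3‑carbaldehyde | COc1cc2oc(-c3ccc(O[Si](C(C)C)(C(C)C)C(C)C)cc3O[Si](C(C)C)(C(C)C)C(C)C)c(C=O)c2c(O)c1CCC(C)(C)O | intermediate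
20 | 2‑(2,4‑dihydroxyphenyl)‑4‑hydroxy‑5‑(3‑hydroxy‑3‑methylbutyl)‑6‑methoxy‑1‑benzofuran‑3‑carbaldehyde (ebenfuran V; no stereocentre) | COc1cc2oc(-c3ccc(O)cc3O)c(C=O)c2c(O)c1CCC(C)(C)O | target

## Step count and risk

Total step count: 15. Longest linear sequence: 11 steps (1 → 2 → 3 → 4 → 5 → 6 → 7 → 11 → 17 → 18 → 19 → 20, that is steps 1–6, 8 and 12–15).

**Step 12 (key step).** The proton shift in ylide 16 may outrun the aldol closure, because the new bond joins two fully substituted carbons next to a bulky ortho silyloxy group; the result would be plain O–H insertion. Carbene dimerisation may also take over if the hindered carbene is slow to meet the hydrogen‑bonded phenol. The fallback avoids the carbene; it sets out from 14 and 11 and returns at 17. The lithium enolate of 14 (LiN(SiMe3)2, THF, −78 °C) is brominated with NBS to give racemic benzyl 2‑bromo‑2‑[2,4‑bis(triisopropylsilyloxy)phenyl]acetate F1. The phenoxide of 11 (Cs2CO3, MeCN, rt) displaces the bromide of F1 to give the aryl ether benzyl 2‑[3‑(benzyloxy)‑2‑(2,2‑dimethoxyacetyl)‑5‑methoxy‑4‑(3‑methyl‑3‑triethylsilyloxybutyl)phenoxy]‑2‑[2,4‑bis(triisopropylsilyloxy)phenyl]acetate F2, which is also what a plain O–H insertion would give. Deprotonation of F2 at its doubly activated α‑carbon (DBU, or LiN(SiMe3)2 at −78 °C with a cold quench) closes C2–C3 by intramolecular aldol addition and gives 17.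

**Step 14.** The cascade may stall if the acetal hydrolyses before C3 ionises, since a formyl group next to C3 disfavours the cation. The free C4 hydroxyl may capture a cation formed at the side chain (chroman closure), or the electron‑rich ring B may shift from C2 to C3. The fallback separates aromatisation from hydrolysis; it sets out from 18 and returns at 19. Heating 18 with N,N‑dimethylformamide dineopentyl acetal (toluene, rt to 80 °C) activates the C3 hydroxyl as a leaving group under neutral conditions and effects decarboxylative dehydration to 2‑[2,4‑bis(triisopropylsilyloxy)phenyl]‑3‑(dimethoxymethyl)‑6‑methoxy‑5‑(3‑methyl‑3‑triethylsilyloxybutyl)‑1‑benzofuran‑4‑ol F3. The acetal and the triethylsilyl ether of F3 are then hydrolysed with PPTS in wet acetone at rt to give 19.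

**Step 13.** Reductive cleavage of the benzylic C2–O1 bond (an aryl ether of a benzylic carbon alpha to an ester) or of the benzylic C3–OH bond may compete with removal of the two benzyl groups. The fallback exposes no sp3 benzylic C–O bond to hydrogen; it sets out from 17 and returns at 19. The benzyl ester is cleaved with KOSiMe3 (THF, rt, then mild acidic work‑up) to 4‑(benzyloxy)‑2‑[2,4‑bis(triisopropylsilyloxy)phenyl]‑3‑(dimethoxymethyl)‑3‑hydroxy‑6‑methoxy‑5‑(3‑methyl‑3‑triethylsilyloxybutyl)‑2,3‑dihydro‑1‑benzofuran‑2‑carboxylic acid F4. The acid cascade of step 14 (1 M HCl, THF, rt) converts F4 into 4‑(benzyloxy)‑2‑[2,4‑bis(triisopropylsilyloxy)phenyl]‑5‑(3‑hydroxy‑3‑methylbutyl)‑6‑methoxy‑1‑benzofuran‑3‑carbaldehyde F5. Hydrogenolysis of the remaining aryl benzyl ether (H2, Pd/C, EtOAc) on the aromatic benzofuran, whose aldehyde is deactivated as a vinylogous ester, gives 19.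

**Step 8.** Oxidative addition and transmetalation at the iodide flanked by two alkoxy groups may be slow, so that protodeiodination or β‑hydride elimination of the alkylpalladium intermediate competes. The fallback uses an sp carbon nucleophile, which is far less sensitive to crowding; it sets out from 7 and returns at 11. Commercial 2‑methylbut‑3‑yn‑2‑ol is silylated (TESOTf, 2,6‑lutidine) to triethyl[(2‑methylbut‑3‑yn‑2‑yl)oxy]silane F6. Sonogashira coupling of F6 with 7 (Pd(PPh3)2Cl2, CuI, Et3N, THF, 50 °C) gives 1‑[2‑(benzyloxy)‑6‑hydroxy‑4‑methoxy‑3‑(3‑methyl‑3‑triethylsilyloxybut‑1‑yn‑1‑yl)phenyl]‑2,2‑dimethoxyethan‑1‑one F7. The triple bond of F7 is saturated with diimide (2‑nitrobenzenesulfonyl hydrazide, Et3N), or with H2 over Pd/C poisoned with diphenyl sulfide, both of which spare the benzyl ether, to give 11.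

**Step 2.** Iodination may occur para instead of ortho to the free hydroxyl (at C5), or twice, since both open positions are activated by three oxygen substituents. The fallback removes the regiochemical question by symmetry; it sets out from 1 and returns at 3. Compound 1 is iodinated first (NIS, 1 equiv, MeCN, 0 °C), which can give only 1‑(2,6‑dihydroxy‑3‑iodo‑4‑methoxyphenyl)ethan‑1‑one F8. The bulky silyl chloride (TIPSCl, imidazole, DMF) then reacts at the hydroxyl of F8 that is not flanked by iodine and gives 3.

## Further compounds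

F1 | step 12 | benzyl 2‑bromo‑2‑[2,4‑bis(triisopropylsilyloxy)phenyl]acetate (racemic) | O=C(OCc1ccccc1)C(Br)c1ccc(O[Si](C(C)C)(C(C)C)C(C)C)cc1O[Si](C(C)C)(C(C)C)C(C)C
F2 | step 12 | benzyl 2‑[3‑(benzyloxy)‑2‑(2,2‑dimethoxyacetyl)‑5‑methoxy‑4‑(3‑methyl‑3‑triethylsilyloxybutyl)phenoxy]‑2‑[2,4‑bis(triisopropylsilyloxy)phenyl]acetate (racemic) | COC(OC)C(=O)c1c(OC(C(=O)OCc2ccccc2)c2ccc(O[Si](C(C)C)(C(C)C)C(C)C)cc2O[Si](C(C)C)(C(C)C)C(C)C)cc(OC)c(CCC(C)(C)O[Si](CC)(CC)CC)c1OCc1ccccc1
F3 | step 14 | 2‑[2,4‑bis(triisopropylsilyloxy)phenyl]‑3‑(dimethoxymethyl)‑6‑methoxy‑5‑(3‑methyl‑3‑triethylsilyloxybutyl)‑1‑benzofuran‑4‑ol | COC(OC)c1c(-c2ccc(O[Si](C(C)C)(C(C)C)C(C)C)cc2O[Si](C(C)C)(C(C)C)C(C)C)oc2cc(OC)c(CCC(C)(C)O[Si](CC)(CC)CC)c(O)c12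
F4 | step 13 | 4‑(benzyloxy)‑2‑[2,4‑bis(triisopropylsilyloxy)phenyl]‑3‑(dimethoxymethyl)‑3‑hydroxy‑6‑methoxy‑5‑(3‑methyl‑3‑triethylsilyloxybutyl)‑2,3‑dihydro‑1‑benzofuran‑2‑carboxylic acid (racemic) | O=C(O)C1(c2ccc(O[Si](C(C)C)(C(C)C)C(C)C)cc2O[Si](C(C)C)(C(C)C)C(C)C)Oc2cc(OC)c(CCC(C)(C)O[Si](CC)(CC)CC)c(OCc3ccccc3)c2C1(O)C(OC)OC
F5 | step 13 | 4‑(benzyloxy)‑2‑[2,4‑bis(triisopropylsilyloxy)phenyl]‑5‑(3‑hydroxy‑3‑methylbutyl)‑6‑methoxy‑1‑benzofuran‑3‑carbaldehyde | COc1cc2oc(-c3ccc(O[Si](C(C)C)(C(C)C)C(C)C)cc3O[Si](C(C)C)(C(C)C)C(C)C)c(C=O)c2c(OCc4ccccc4)c1CCC(C)(C)O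
F6 | step 8 | triethyl[(2‑methylbut‑3‑yn‑2‑yl)oxy]silane | C#CC(C)(C)O[Si](CC)(CC)CC
F7 | step 8 | 1‑[2‑(benzyloxy)‑6‑hydroxy‑4‑methoxy‑3‑(3‑methyl‑3‑triethylsilyloxybut‑1‑yn‑1‑yl)phenyl]‑2,2‑dimethoxyethan‑1‑one | COC(OC)C(=O)c1c(O)cc(OC)c(C#CC(C)(C)O[Si](CC)(CC)CC)c1OCc1ccccc1
F8 | step 2 | 1‑(2,6‑dihydroxy‑3‑iodo‑4‑methoxyphenyl)ethan‑1‑one | CC(=O)c1c(O)cc(OC)c(I)c1O
A1 | alternative 1 | 3‑[2,4‑bis(benzyloxy)benzoyl]‑4,6‑dihydroxy‑1‑benzofuran‑2(3H)‑one | O=C1Oc2cc(O)cc(O)c2C1C(=O)c1ccc(OCc2ccccc2)cc1OCc1ccccc1
A2 | alternative 1 | methyl 2‑[2,4‑bis(benzyloxy)phenyl]‑4,6‑dihydroxy‑1‑benzofuran‑3‑carboxylate | COC(=O)c1c(-c2ccc(OCc3ccccc3)cc2OCc2ccccc2)oc2cc(O)cc(O)c12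
A3 | alternative 2 | methyl 2‑[2,4‑bis(tert‑butyldimethylsilyloxy)phenyl]‑5‑(2‑diazoacetyl)furan‑3‑carboxylate | COC(=O)c1cc(C(=O)C=[N+]=[N-])oc1-c1ccc(O[Si](C)(C)C(C)(C)C)cc1O[Si](C)(C)C(C)(C)C
A4 | alternative 2 | triethyl[(6‑methoxy‑2‑methylhex‑5‑yn‑2‑yl)oxy]silane | COC#CCCC(C)(C)O[Si](CC)(CC)CC
A5 | alternative 2 | methyl 2‑[2,4‑bis(tert‑butyldimethylsilyloxy)phenyl]‑4‑hydroxy‑6‑methoxy‑5‑(3‑methyl‑3‑triethylsilyloxybutyl)‑1‑benzofuran‑3‑carboxylate | COC(=O)c1c(-c2ccc(O[Si](C)(C)C(C)(C)C)cc2O[Si](C)(C)C(C)(C)C)oc2cc(OC)c(CCC(C)(C)O[Si](CC)(CC)CC)c(O)c12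
A6 | alternative 3 | 4‑hydroxy‑3‑[3‑(3‑hydroxy‑3‑methylbutyl)‑4‑methoxy‑2‑(methoxymethoxy)phenyl]‑7‑(methoxymethoxy)‑2H‑chromen‑2‑one | O=c1oc2cc(OCOC)ccc2c(O)c1-c1ccc(OC)c(CCC(C)(C)O)c1OCOC
A7 | alternative 3 | 8‑(3‑hydroxy‑3‑methylbutyl)‑9‑methoxy‑3,7‑bis(methoxymethoxy)‑6H‑benzofuro[3,2‑c]chromen‑6‑one | O=c1oc2cc(OCOC)ccc2c2oc3cc(OC)c(CCC(C)(C)O)c(OCOC)c3c12
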